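The runs were generated by integration on assumed constants, and the scatter is random.

If no reagent goes to the self-condensation product, the flask's 0.800 M of reagent covers 2.00 equivalents per substrate, as many as a bis adduct holds, so on paper substrate and mono adduct both end at zero. If instead the flask stops at its last zeta reading, the substrate stays at 42 %.

| flask | substrate | reagent | remark | time |
|---|---|---|---|---|
| zeta | 0.40 M | 0.80 M | the very flask that is asked about, followed so far |  |
| theta | 0.80 M | 0.80 M | run made earlier |  |
| flask | 0.40 M | 0.800 M |  | 5.0 h |

| run | time / min | substrate / % | mono adduct / % |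
|---|---|---|---|
| zeta | 12.0 | 77 | 21 |
| zeta | 25.0 | 63 | 29 |
| zeta | 40.0 | 54 | 31 |
| zeta | 50.0 | 51 | 33 |
| zeta | 60.0 | 42 | 27 |
| theta | 10.0 | 81 | 22 |
| theta | 20.0 | 69 | 25 |
| theta | 30.0 | 61 | 28 |
| theta | 60.0 | 55 | 29 |
| theta | 120 | 47 | 34 |

(scatter of a reading: 2 percentage points)

- reactions considered so far: reagent + bis adduct -> tris adduct; reagent + mono adduct -> bis adduct; bis adduct <-> isomer of the product; 2 reagent -> self-condensation product; substrate + reagent -> mono adduct

- the substrate standing at 5.0 h, as a percentage of the substrate charged
- the mono adduct standing at 5.0 h, as a percentage of the substrate charged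
- the bis adduct standing at 5.0 h, as a percentage of the substrate charged
- the tris adduct standing at 5.0 h, as a percentage of the substrate charged

The real flask lies between these two versions, and I place it by counting bound reagent. A mono adduct holds one reagent, and a bis adduct or its isomer holds two. I take tris adduct to be a small correction and drop it. So the bound equivalents per substrate are 2 − 2[substrate] − [mono adduct], as fractions. Zeta has reached 0.890 at 60.0 min, with its substrate still falling. Theta's last reading gives 0.720, which is 72.0 % of its reagent, and I assume theta has stopped there.

At 0.800 M of reagent charged, I let the adducts' share of the reagent be [substrate charged] / ([substrate charged] + h), where h is the capture charge: the substrate charge at which adducts and self-condensation take equal shares. Theta gives h = 0.311 M. For this flask the share is 56.2 %, so 1.12 equivalents are bound, which is more than 0.890. With mono adduct held at 30.3 %, the mean of the zeta readings from 40.0 min on, my substrate is 28.6 %.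

The forecast differs, with less substrate than mine: 20 % substrate, 30 % mono adduct, 30 % bis adduct and 10 % tris adduct, calling the split “this split is a guess”.

The flask gives 28.7 % substrate, 29.1 % mono adduct, 37.3 % bis adduct and 0.410 % tris adduct.

    reagent + bis adduct → tris adduct (k = 1.18 × 10⁻⁵ /M/s)
    reagent + mono adduct → bis adduct (k = 7.72 × 10⁻⁴ /M/s)
    bis adduct ⇌ isomer of the product (K = 0.120, k = 1.95 × 10⁻⁴ /s)
    2 reagent → self-condensation product (k = 2.37 × 10⁻⁴ /M/s)
    substrate + reagent → mono adduct (k = 5.74 × 10⁻⁴ /M/s)

In this flask self-condensation has half of its turnover up to 5.0 h behind it by 0.238 h, and the reagent stands at 42.3 % of its charge at 0.500 h. The substrate step has 94 % of its turnover up to 5.0 h behind it at 2.50 h, with reagent at 6.67 % of its charge, and reagent, the limiting reagent, ends at 1.4 % of its charge against 29 % of the substrate. With tris adduct dropped, the flask's substrate and mono adduct count to a bound share of 56.7 % of the reagent charged, and the forecast's count to 65.0 %.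

In a neighbour flask with 0.24 M of substrate, the rest as in this flask, h gives a share of 43.5 %, or 1.45 equivalents. That neighbour flask computes to 19.1 % substrate and 24.1 % mono adduct, which count to 1.38.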